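**Retrosynthetic overview**
1. Target 23 ⇐ 22 by cleavage of the one methyl ether that sits ortho to the isobutyryl carbonyl (O4'); 22 ⇐ 21 by removal of three benzyl ethers.
2. Feature: ring B reads C1'(CH2Ar)–C2'(O)–C3'(isopentyl)–C4'(O)–C5'(isobutyryl)–C6'(O). C4'–C5' is the triple bond of a β-alkoxy ynone, and C3'=C2'–C1'=C6' is the 2-silyloxy-4-benzyloxy diene of a 2,4-disubstituted cyclohexane-1,3-dione. An Alder–Rickert sequence forms C3'–C4' and C5'–C6', and the two sp3 ring carbons leave as ethylene.
3. Diene 13 ⇐ benzyl enol ether 12 ⇐ dione 11 ⇐ 4-isopentylcyclohexane-1,3-dione 9 + ring A aldehyde 5. The isopentyl group is installed before ring A is attached, so no enolate alkylation is run beside the enolisable ring A acetyl group; in step 8 that acetyl group is simply silylated as well.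
4. Ring A is carried from 2,4,6-trihydroxytoluene (C-acetylation, O-methylation para to the acetyl group, formylation, benzylation). Ring B is the only ring formed in the route (step 11).
5. Ynone 18 ⇐ lithium methoxyacetylide + 2-methylpropanal, then oxidation.

Key step: step 11

Remark: the ynol ether is used as its methyl ether, because an ethyl ynol ether can lose ethylene by retro-ene reaction at cycloaddition temperatures and is the harder ether to cleave later; all chiral intermediates are racemic and their centres disappear in step 8, 10 or 11.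

**Route**

Step 1
Reactants: 1 2,4,6-trihydroxytoluene
Product: 2 1-(2,4,6-trihydroxy-3-methylphenyl)ethan-1-one
Conditions: AcCl, AlCl3, PhNO2/CH2Cl2, 0 °C to rt; aq. HCl
Reagents that add atoms: acetyl chloride, CC(=O)Cl
Why: Friedel–Crafts C-acylation at one of the two equivalent free ring positions, after which the acyl group deactivates the ring against a second acylation.

Step 2
Reactants: 2 1-(2,4,6-trihydroxy-3-methylphenyl)ethan-1-one
Product: 3 1-(2,6-dihydroxy-4-methoxy-3-methylphenyl)ethan-1-one
Conditions: Me2SO4 (1.0 equiv), K2CO3, acetone, rt to reflux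
Reagents that add atoms: dimethyl sulfate, COS(=O)(=O)OC
Why: Williamson O-methylation with one equivalent of reagent should go to the 4-OH, the only hydroxyl not hydrogen-bonded to the acetyl group and the most acidic one (para to the ketone).

Step 3
Reactants: 3 1-(2,6-dihydroxy-4-methoxy-3-methylphenyl)ethan-1-one
Product: 4 3-acetyl-2,4-dihydroxy-6-methoxy-5-methylbenzaldehyde
Conditions: Cl2CHOMe, TiCl4, CH2Cl2, –10 to 0 °C; aq. HCl
Reagents that add atoms: dichloromethyl methyl ether, COC(Cl)Cl; water, O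
Why: Rieche formylation at the only unsubstituted ring carbon, which is activated by an ortho hydroxyl, an ortho methoxy and a para hydroxyl group.

Step 4
Reactants: 4 3-acetyl-2,4-dihydroxy-6-methoxy-5-methylbenzaldehyde
Product: 5 3-acetyl-2,4-bis(benzyloxy)-6-methoxy-5-methylbenzaldehyde
Conditions: BnBr (2.5 equiv), K2CO3, n-Bu4NI (cat.), DMF, 50 °C
Reagents that add atoms: benzyl bromide, BrCc1ccccc1
Why: Williamson benzylation of both chelated phenols in a dipolar aprotic solvent; the ring is fully substituted, so only O-alkylation is open.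

Step 5
Reactants: 6 3-ethoxycyclohex-2-en-1-one; 7 1-iodo-3-methylbutane
Product: 9 racemic 4-(3-methylbutyl)cyclohexane-1,3-dione, via 6-alkylated ethoxyenone 8 (not isolated)
Conditions: LDA, THF, –78 °C; 7, DMPU, –78 °C to rt; then 2 M HCl, THF, rt
Reagents that add atoms: water, O
Why: Stork–Danheiser alkylation (LDA forms the kinetic α'-enolate at C6 of the vinylogous ester, which is alkylated by the primary iodide), followed by acid hydrolysis of the enol ether to the 4-substituted 1,3-dione.

Step 6
Reactants: 9 racemic 4-(3-methylbutyl)cyclohexane-1,3-dione; 5 3-acetyl-2,4-bis(benzyloxy)-6-methoxy-5-methylbenzaldehyde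
Product: 11 racemic 2-{[3-acetyl-2,4-bis(benzyloxy)-6-methoxy-5-methylphenyl]methyl}-4-(3-methylbutyl)cyclohexane-1,3-dione, via Knoevenagel alkylidene-dione 10 (not isolated)
Conditions: Hantzsch ester (1.1 equiv), L-proline (20 mol%), CH2Cl2, rt to 40 °C
Reagents that add atoms: none
Why: Organocatalytic three-component reductive alkylation (proline-catalysed Knoevenagel condensation, then conjugate hydride transfer from the Hantzsch ester to the alkylidene dione), which should monoalkylate C2 and leave the hindered aryl ketone untouched.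

Step 7
Reactants: 11 racemic 2-{[3-acetyl-2,4-bis(benzyloxy)-6-methoxy-5-methylphenyl]methyl}-4-(3-methylbutyl)cyclohexane-1,3-dione
Product: 12 racemic 2-{[3-acetyl-2,4-bis(benzyloxy)-6-methoxy-5-methylphenyl]methyl}-3-(benzyloxy)-6-(3-methylbutyl)cyclohex-2-en-1-one
Conditions: BnOH, PPh3, DIAD, THF, 0 °C to rt
Reagents that add atoms: benzyl alcohol, OCc1ccccc1
Why: Mitsunobu O-alkylation of the acidic 1,3-dione should benzylate the enol oxygen remote from the C4 side chain, since the other oxygen is flanked by both the C2 arylmethyl and the C4 isopentyl group; the minor regioisomer can be hydrolysed back to 11.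

Step 8
Reactants: 12 racemic 2-{[3-acetyl-2,4-bis(benzyloxy)-6-methoxy-5-methylphenyl]methyl}-3-(benzyloxy)-6-(3-methylbutyl)cyclohex-2-en-1-one
Product: 13 4-(benzyloxy)-3-({2,4-bis(benzyloxy)-6-methoxy-5-methyl-3-[1-(trimethylsilyloxy)ethenyl]phenyl}methyl)-1-(3-methylbutyl)-2-(trimethylsilyloxy)cyclohexa-1,3-diene
Conditions: LDA (3 equiv), TMSCl (4 equiv, present from the start), THF, –78 to –30 °C; pentane, filtration; used crude
Reagents that add atoms: chlorotrimethylsilane, C[Si](C)(C)Cl
Why: Kinetic enolisation with in situ O-silylation: LDA removes the proton at the only α'-carbon (C6, bearing isopentyl) to give the cross-conjugated 2-silyloxy diene, and the aryl methyl ketone, which would otherwise consume the base, is converted by the extra equivalent into its silyl enol ether.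

Step 9
Reactants: 14 2-chloro-1,1-dimethoxyethane; 15 2-methylpropanal
Product: 17 racemic 1-methoxy-4-methylpent-1-yn-3-ol, via lithium methoxyacetylide 16 (not isolated)
Conditions: LiNEt2 (3 equiv, from Et2NH and n-BuLi), THF, 0 °C; then 15, –78 °C; aq. NaHCO3
Reagents that add atoms: none
Why: Double elimination (HCl, then MeOH) from the chloroacetal and deprotonation by three equivalents of LiNEt2 gives the alkoxyacetylide, which undergoes 1,2-addition to the aldehyde; the carbinol centre is racemic and is removed in step 10.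

Step 10
Reactants: 17 racemic 1-methoxy-4-methylpent-1-yn-3-ol
Product: 18 1-methoxy-4-methylpent-1-yn-3-one
Conditions: MnO2 (activated, excess), CH2Cl2, rt; filtration; used as a solution
Reagents that add atoms: none
Why: MnO2 oxidation of a propargylic alcohol under neutral anhydrous conditions, which should spare the acid-sensitive ynol ether.

Step 11
Reactants: 13 4-(benzyloxy)-3-({2,4-bis(benzyloxy)-6-methoxy-5-methyl-3-[1-(trimethylsilyloxy)ethenyl]phenyl}methyl)-1-(3-methylbutyl)-2-(trimethylsilyloxy)cyclohexa-1,3-diene; 18 1-methoxy-4-methylpent-1-yn-3-one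
Product: 21 1-[3-{[3-acetyl-2,4-bis(benzyloxy)-6-methoxy-5-methylphenyl]methyl}-2-(benzyloxy)-4-hydroxy-6-methoxy-5-(3-methylbutyl)phenyl]-2-methylpropan-1-one, via bicyclo[2.2.2]octa-2,5-diene cycloadduct 19 (not isolated), via bis-silylated arene 20 (not isolated)
Conditions: 18 (3 equiv), BHT (cat.), PhMe, sealed tube, 110 °C then 150 °C; then 1 M HCl, THF, 0 °C
Reagents that add atoms: none
Why: Proposed new method: the 2-silyloxy-4-benzyloxy diene of 13 should add the ynone across its termini C1 and C4 in a [4+2] cycloaddition (concerted but asynchronous, or Mukaiyama–Michael addition followed by closure of the allenolate onto the oxocarbenium carbon), forming C3'–C4' and C5'–C6', and the bicyclo[2.2.2]octa-2,5-diene 19 should then extrude its C7–C8 bridge as ethylene in a retro-[4+2] driven by aromatisation. The closest known reaction is the Alder–Rickert sequence of 1-alkoxy-3-silyloxycyclohexa-1,3-dienes with acetylenic ketones and esters; a β-alkoxy ynone has not been used as the 2π partner. Ring B is closed in the intermolecular [4+2] step, in which both new bonds go to the alkyne carbons, and becomes aromatic in the cycloreversion. No stereocentre survives: the two bridgehead centres of 19 are tied to each other by the bicycle and vanish when ethylene leaves. The step needs a single orientation of the unsymmetrical ynone: both oxygen donors of the diene (OSiMe3 on C2, OBn on C4) put the largest HOMO coefficient on C1, the isopentyl-bearing terminus, which pairs with the methoxy-bearing β-carbon of the ynone, and the position of the diene itself was fixed in step 8. The methyl ynol ether has no β-hydrogen and cannot fragment to a ketene at these temperatures, and the mild acid at the end only hydrolyses the aryl silyl ether and the silyl enol ether of 20.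

Step 12
Reactants: 21 1-[3-{[3-acetyl-2,4-bis(benzyloxy)-6-methoxy-5-methylphenyl]methyl}-2-(benzyloxy)-4-hydroxy-6-methoxy-5-(3-methylbutyl)phenyl]-2-methylpropan-1-one
Product: 22 1-[3-[(3-acetyl-2,4-dihydroxy-6-methoxy-5-methylphenyl)methyl]-2,4-dihydroxy-6-methoxy-5-(3-methylbutyl)phenyl]-2-methylpropan-1-one
Conditions: BCl3 (1 M in CH2Cl2, 8 equiv), C6HMe5 (6 equiv), CH2Cl2, –78 °C; MeOH, then aq. work-up
Reagents that add atoms: none
Why: Lewis-acid debenzylation: BCl3 ionises the three aryl benzyl ethers at –78 °C and pentamethylbenzene traps the benzyl cations by Friedel–Crafts alkylation, while aryl methyl ethers should be inert at this temperature.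

Step 13
Reactants: 22 1-[3-[(3-acetyl-2,4-dihydroxy-6-methoxy-5-methylphenyl)methyl]-2,4-dihydroxy-6-methoxy-5-(3-methylbutyl)phenyl]-2-methylpropan-1-one
Product: 23 1-[3-[(3-acetyl-2,4-dihydroxy-6-methoxy-5-methylphenyl)methyl]-2,4,6-trihydroxy-5-(3-methylbutyl)phenyl]-2-methylpropan-1-one (CNP0238575.0)
Conditions: BCl3 (excess), CH2Cl2, 0 °C to rt, monitored; MeOH, then aq. HCl
Reagents that add atoms: none
Why: Chelation-controlled Lewis-acid demethylation: excess BCl3 should bind the isobutyryl carbonyl together with the neighbouring 4'-methoxy oxygen and chloride removes that methyl group as MeCl, whereas the ring A methoxy group has no ortho carbonyl and should survive.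

**Compound list**
1 | 2,4,6-trihydroxytoluene | Cc1c(O)cc(O)cc1O | starting material
2 | 1-(2,4,6-trihydroxy-3-methylphenyl)ethan-1-one | CC(=O)c1c(O)cc(O)c(C)c1O | intermediate
3 | 1-(2,6-dihydroxy-4-methoxy-3-methylphenyl)ethan-1-one | CC(=O)c1c(O)cc(OC)c(C)c1O | intermediate
4 | 3-acetyl-2,4-dihydroxy-6-methoxy-5-methylbenzaldehyde | CC(=O)c1c(O)c(C=O)c(OC)c(C)c1O | intermediate
5 | 3-acetyl-2,4-bis(benzyloxy)-6-methoxy-5-methylbenzaldehyde | CC(=O)c1c(OCc2ccccc2)c(C=O)c(OC)c(C)c1OCc1ccccc1 | intermediate
6 | 3-ethoxycyclohex-2-en-1-one | CCOC1=CC(=O)CCC1 | starting material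
7 | 1-iodo-3-methylbutane | CC(C)CCI | starting material
8 | 3-ethoxy-6-(3-methylbutyl)cyclohex-2-en-1-one (racemic) | CCOC1=CC(=O)C(CCC(C)C)CC1 | intermediate (not isolated)
9 | 4-(3-methylbutyl)cyclohexane-1,3-dione (racemic) | O=C1CC(=O)C(CCC(C)C)CC1 | intermediate
10 | 2-{[3-acetyl-2,4-bis(benzyloxy)-6-methoxy-5-methylphenyl]methylidene}-4-(3-methylbutyl)cyclohexane-1,3-dione (racemic, either alkene geometry) | O=C1CCC(CCC(C)C)C(=O)C1=Cc1c(OC)c(C)c(OCc2ccccc2)c(C(C)=O)c1OCc1ccccc1 | intermediate (not isolated)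
11 | 2-{[3-acetyl-2,4-bis(benzyloxy)-6-methoxy-5-methylphenyl]methyl}-4-(3-methylbutyl)cyclohexane-1,3-dione (racemic at C4, largely enolised) | O=C1CCC(CCC(C)C)C(=O)C1Cc1c(OC)c(C)c(OCc2ccccc2)c(C(C)=O)c1OCc1ccccc1 | intermediate
12 | 2-{[3-acetyl-2,4-bis(benzyloxy)-6-methoxy-5-methylphenyl]methyl}-3-(benzyloxy)-6-(3-methylbutyl)cyclohex-2-en-1-one (racemic) | O=C1C(CCC(C)C)CCC(OCc2ccccc2)=C1Cc1c(OC)c(C)c(OCc2ccccc2)c(C(C)=O)c1OCc1ccccc1 | intermediate
13 | 4-(benzyloxy)-3-({2,4-bis(benzyloxy)-6-methoxy-5-methyl-3-[1-(trimethylsilyloxy)ethenyl]phenyl}methyl)-1-(3-methylbutyl)-2-(trimethylsilyloxy)cyclohexa-1,3-diene | C[Si](C)(C)OC1=C(CCC(C)C)CCC(OCc2ccccc2)=C1Cc1c(OC)c(C)c(OCc2ccccc2)c(C(=C)O[Si](C)(C)C)c1OCc1ccccc1 | intermediate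
14 | 2-chloro-1,1-dimethoxyethane | COC(CCl)OC | starting material
15 | 2-methylpropanal | CC(C)C=O | starting material
16 | lithium methoxyacetylide | [Li]C#COC | intermediate (not isolated)
17 | 1-methoxy-4-methylpent-1-yn-3-ol (racemic) | COC#CC(O)C(C)C | intermediate
18 | 1-methoxy-4-methylpent-1-yn-3-one | COC#CC(=O)C(C)C | intermediate
19 | bicyclo[2.2.2]octa-2,5-diene cycloadduct: C1 3-methylbutyl, C2 methoxy, C3 2-methylpropanoyl, C4 benzyloxy, C5 arylmethyl (ring A as in 13), C6 trimethylsilyloxy, C7–C8 ethano bridge; racemic, the two bridgehead centres are tied to each other by the bicycle | CC(C)CCC12CCC(OCc3ccccc3)(C(Cc4c(OC)c(C)c(OCc5ccccc5)c(C(=C)O[Si](C)(C)C)c4OCc4ccccc4)=C1O[Si](C)(C)C)C(C(=O)C(C)C)=C2OC | intermediate (not isolated)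
20 | 1-[2-(benzyloxy)-3-({2,4-bis(benzyloxy)-6-methoxy-5-methyl-3-[1-(trimethylsilyloxy)ethenyl]phenyl}methyl)-6-methoxy-5-(3-methylbutyl)-4-(trimethylsilyloxy)phenyl]-2-methylpropan-1-one | COc1c(CCC(C)C)c(O[Si](C)(C)C)c(Cc2c(OC)c(C)c(OCc3ccccc3)c(C(=C)O[Si](C)(C)C)c2OCc2ccccc2)c(OCc2ccccc2)c1C(=O)C(C)C | intermediate (not isolated)
21 | 1-[3-{[3-acetyl-2,4-bis(benzyloxy)-6-methoxy-5-methylphenyl]methyl}-2-(benzyloxy)-4-hydroxy-6-methoxy-5-(3-methylbutyl)phenyl]-2-methylpropan-1-one | COc1c(CCC(C)C)c(O)c(Cc2c(OC)c(C)c(OCc3ccccc3)c(C(C)=O)c2OCc2ccccc2)c(OCc2ccccc2)c1C(=O)C(C)C | intermediate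
22 | 1-[3-[(3-acetyl-2,4-dihydroxy-6-methoxy-5-methylphenyl)methyl]-2,4-dihydroxy-6-methoxy-5-(3-methylbutyl)phenyl]-2-methylpropan-1-one | COc1c(C)c(O)c(C(C)=O)c(O)c1Cc1c(O)c(CCC(C)C)c(OC)c(C(=O)C(C)C)c1O | intermediate
23 | 1-[3-[(3-acetyl-2,4-dihydroxy-6-methoxy-5-methylphenyl)methyl]-2,4,6-trihydroxy-5-(3-methylbutyl)phenyl]-2-methylpropan-1-one | COc1c(C)c(O)c(C(C)=O)c(O)c1Cc1c(O)c(CCC(C)C)c(O)c(C(=O)C(C)C)c1O | target

**Step count**
Total: 13 steps. Longest linear sequence: 10 steps (steps 1–4, 6–8, 11–13); steps 5 and 9–10 are side branches.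

**Steps most likely to fail**

1. Step 11 (Alder–Rickert with a β-alkoxy ynone). The push–pull ynone may be too weak a 2π partner for a diene whose four carbons are all substituted. Diene decomposition, or silyl transfer after the first C–C bond to an open-chain Michael adduct, could then outrun ring closure, and the orientation could be partly reversed. Fallback (known chemistry, methylene-bridge coupling of two acylphloroglucinols), setting out from 3 and returning at 23: phloroglucinol is C-acylated with isobutyryl chloride and AlCl3 to 2-methyl-1-(2,4,6-trihydroxyphenyl)propan-1-one F1. This is C-prenylated with prenyl bromide in aqueous KOH to 2-methyl-1-[2,4,6-trihydroxy-3-(3-methylbut-2-en-1-yl)phenyl]propan-1-one F2 and hydrogenated (H2, Pd/C) to 2-methyl-1-[2,4,6-trihydroxy-3-(3-methylbutyl)phenyl]propan-1-one F3. Compound 3 is converted with CH2O and Me2NH into the Mannich base 1-{3-[(dimethylamino)methyl]-2,6-dihydroxy-4-methoxy-5-methylphenyl}ethan-1-one F4. Heating F4 with F3 in dioxane should release the ortho-quinone methide of ring A, which alkylates the one free ring carbon of F3 and gives 23 directly.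

2. Step 13 (selective demethylation). Chemoselectivity between the two methyl ethers may be lost. The 4'-ether is the second ortho ether of a carbonyl that O6' already holds in a boron chelate, so its cleavage may be slow enough for the ring A ether to be attacked as well. Fallback, setting out from 22 and returning at 23: 22 is peracetylated (Ac2O, pyridine, DMAP) to the tetraacetate of 22 F5, in which O6' is capped as a non-chelating ester. BCl3 (CH2Cl2, –78 to 0 °C) can then use the free isobutyryl carbonyl to cleave the 4'-methyl ether as a first ortho ether, giving the 4'-hydroxy tetraacetate F6. K2CO3 in MeOH removes the four acetates and should give 23.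

3. Step 7 (regioselective enol ether formation). Benzylation on the oxygen next to the isopentyl-bearing carbon, or competing C-benzylation, would give material that cannot lead to diene 13. Fallback, setting out from 5 and returning at 12, forms the enol ether on a symmetrical dione and alkylates afterwards with the acetyl group masked. Cyclohexane-1,3-dione and 5 (Hantzsch ester, L-proline) give 2-{[3-acetyl-2,4-bis(benzyloxy)-6-methoxy-5-methylphenyl]methyl}cyclohexane-1,3-dione F7. BnOH, PPh3 and DIAD give the single possible enol ether 2-{[3-acetyl-2,4-bis(benzyloxy)-6-methoxy-5-methylphenyl]methyl}-3-(benzyloxy)cyclohex-2-en-1-one F8. LiHMDS (1 equiv, –78 °C) then TBSOTf should silylate the more acidic aryl methyl ketone to 3-(benzyloxy)-2-[(2,4-bis(benzyloxy)-3-{1-[(tert-butyldimethylsilyl)oxy]ethenyl}-6-methoxy-5-methylphenyl)methyl]cyclohex-2-en-1-one F9. LDA, 7 and DMPU alkylate the only α'-carbon to 3-(benzyloxy)-2-[(2,4-bis(benzyloxy)-3-{1-[(tert-butyldimethylsilyl)oxy]ethenyl}-6-methoxy-5-methylphenyl)methyl]-6-(3-methylbutyl)cyclohex-2-en-1-one F10, and TBAF with AcOH returns the acetyl group to give 12.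

Further compounds
F1 | step 11 | 2-methyl-1-(2,4,6-trihydroxyphenyl)propan-1-one | CC(C)C(=O)c1c(O)cc(O)cc1O
F2 | step 11 | 2-methyl-1-[2,4,6-trihydroxy-3-(3-methylbut-2-en-1-yl)phenyl]propan-1-one | CC(C)C(=O)c1c(O)cc(O)c(CC=C(C)C)c1O
F3 | step 11 | 2-methyl-1-[2,4,6-trihydroxy-3-(3-methylbutyl)phenyl]propan-1-one | CC(C)C(=O)c1c(O)cc(O)c(CCC(C)C)c1O
F4 | step 11 | 1-{3-[(dimethylamino)methyl]-2,6-dihydroxy-4-methoxy-5-methylphenyl}ethan-1-one | CC(=O)c1c(O)c(CN(C)C)c(OC)c(C)c1O
F5 | step 13 | tetraacetate of 22 (all four phenols acetylated) | COc1c(C)c(OC(C)=O)c(C(C)=O)c(OC(C)=O)c1Cc1c(OC(C)=O)c(CCC(C)C)c(OC)c(C(=O)C(C)C)c1OC(C)=O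
F6 | step 13 | 4'-hydroxy tetraacetate (F5 with the 4'-methyl ether cleaved) | COc1c(C)c(OC(C)=O)c(C(C)=O)c(OC(C)=O)c1Cc1c(OC(C)=O)c(CCC(C)C)c(O)c(C(=O)C(C)C)c1OC(C)=O
F7 | step 7 | 2-{[3-acetyl-2,4-bis(benzyloxy)-6-methoxy-5-methylphenyl]methyl}cyclohexane-1,3-dione | O=C1CCCC(=O)C1Cc1c(OC)c(C)c(OCc2ccccc2)c(C(C)=O)c1OCc1ccccc1
F8 | step 7 | 2-{[3-acetyl-2,4-bis(benzyloxy)-6-methoxy-5-methylphenyl]methyl}-3-(benzyloxy)cyclohex-2-en-1-one | O=C1CCCC(OCc2ccccc2)=C1Cc1c(OC)c(C)c(OCc2ccccc2)c(C(C)=O)c1OCc1ccccc1
F9 | step 7 | 3-(benzyloxy)-2-[(2,4-bis(benzyloxy)-3-{1-[(tert-butyldimethylsilyl)oxy]ethenyl}-6-methoxy-5-methylphenyl)methyl]cyclohex-2-en-1-one | O=C1CCCC(OCc2ccccc2)=C1Cc1c(OC)c(C)c(OCc2ccccc2)c(C(=C)O[Si](C)(C)C(C)(C)C)c1OCc1ccccc1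
F10 | step 7 | 3-(benzyloxy)-2-[(2,4-bis(benzyloxy)-3-{1-[(tert-butyldimethylsilyl)oxy]ethenyl}-6-methoxy-5-methylphenyl)methyl]-6-(3-methylbutyl)cyclohex-2-en-1-one (racemic) | O=C1C(CCC(C)C)CCC(OCc2ccccc2)=C1Cc1c(OC)c(C)c(OCc2ccccc2)c(C(=C)O[Si](C)(C)C(C)(C)C)c1OCc1ccccc1
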